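**Retrosynthetic overview**
1. Last step: unmask the ring-A 3-OH (MOM ether). All other functional groups are already in place.
2. Key disconnection is the ring-A aryl–C(=O) bond. A ring-A aryllithium (from the 2-bromobenzaldehyde, CHO masked in situ as a lithium morpholino alkoxide) attacks a ring-B acyl donor, the acetonide of 7-hydroxy-2,2-dimethylchromene-8-carboxylic acid. One pot releases the ketone, the chromenol OH and the CHO.
3. Ring A comes from 1-bromo-2,5-dimethoxy-4-methylbenzene: lithiation between Br and OMe then DMF, double demethylation, then MOM on the free OH and prenyl on the CHO-chelated OH.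
4. Ring B comes from the acetonide of 2,6-dihydroxybenzoic acid: O-(1,1-dimethylpropargyl)ation, then aromatic Claisen and oxa-6π closure.
5. Ring order: both benzene rings are bought. The 2H-pyran is the only ring formed (before the coupling), and the purchased dioxinone ring is opened in the coupling.

Assumption: the target SMILES has no stereocentre and no stereogenic double bond, so it is achiral, "single enantiomer" needs no stereocontrol, and it is made in the open keto-aldehyde form drawn.

**Step 1**
Reactants: 1 1-bromo-2,5-dimethoxy-4-methylbenzene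
Product: 4 2-bromo-3,6-dimethoxy-5-methylbenzaldehyde, via aryllithium 2 (not isolated), via lithium hemiaminal alkoxide 3 (not isolated)
Conditions: LDA (commercial solution, 1.15 equiv), THF, −78 °C, 1 h; DMF (3 equiv), −78 → 0 °C; 1 M aq HCl
Reagents that add atoms: N,N-dimethylformamide (DMF), CN(C)C=O
Why: In this directed ortho-lithiation/formylation the ring H flanked by Br and OMe is by far the most acidic, non-nucleophilic LDA deprotonates it instead of exchanging Br, the o-bromoaryllithium keeps its LiBr at −78 °C, and no stereocentre is formed.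

**Step 2**
Reactants: 4 2-bromo-3,6-dimethoxy-5-methylbenzaldehyde
Product: 6 2-bromo-3,6-dihydroxy-5-methylbenzaldehyde, via bis(dibromoboryl) ether 5 (not isolated)
Conditions: BBr3 (3 equiv), CH2Cl2, −78 °C → rt; H2O, 0 °C
Reagents that add atoms: none
Why: BBr3 Lewis-acid ether cleavage removes both aryl methyl ethers while the aryl bromide and the non-enolisable aldehyde are inert.

**Step 3**
Reactants: 6 2-bromo-3,6-dihydroxy-5-methylbenzaldehyde
Product: 7 2-bromo-6-hydroxy-3-(methoxymethoxy)-5-methylbenzaldehyde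
Conditions: MOMCl (1.05 equiv), K2CO3 (1.1 equiv), acetone, N2, 0 °C → rt
Reagents that add atoms: chloromethyl methyl ether (MOMCl), COCCl
Why: This Williamson-type O-alkylation is chemoselective because the 6-OH is locked in a hydrogen bond to the CHO and flanked by CH3 and CHO, so one equivalent of MOMCl takes only the free, more acidic 3-OH next to Br.

**Step 4**
Reactants: 7 2-bromo-6-hydroxy-3-(methoxymethoxy)-5-methylbenzaldehyde
Product: 8 2-bromo-3-(methoxymethoxy)-5-methyl-6-[(3-methylbut-2-en-1-yl)oxy]benzaldehyde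
Conditions: prenyl bromide (1.3 equiv), K2CO3 (2 equiv), DMF, rt, 12 h
Reagents that add atoms: prenyl bromide (1-bromo-3-methylbut-2-ene), CC(C)=CCBr
Why: Williamson ether synthesis (SN2 at the primary allylic bromide) alkylates the only remaining phenol in polar aprotic medium, and the MOM ether, CHO and ArBr tolerate carbonate base.

**Step 5**
Reactants: 9 5-hydroxy-2,2-dimethyl-4H-1,3-benzodioxin-4-one
Product: 10 2,2-dimethyl-5-[(2-methylbut-3-yn-2-yl)oxy]-4H-1,3-benzodioxin-4-one
Conditions: 3-chloro-3-methylbut-1-yne (1.5 equiv), DBU (1.6 equiv), CuCl2·2H2O (1 mol %), MeCN, 0 °C → rt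
Reagents that add atoms: 3-chloro-3-methylbut-1-yne, CC(C)(Cl)C#C
Why: Copper-catalysed O-propargylation of the phenoxide with the tertiary propargylic chloride gives the 1,1-dimethylpropargyl aryl ether under conditions that leave the lactone-acetal untouched.

**Step 6**
Reactants: 10 2,2-dimethyl-5-[(2-methylbut-3-yn-2-yl)oxy]-4H-1,3-benzodioxin-4-one
Product: 13 7-hydroxy-2,2-dimethyl-2H-chromene-8-carboxylic acid acetonide (pyrano-fused 2,2-dimethyl-1,3-benzodioxin-4-one), via allenylphenol 11 (not isolated), via ortho-quinone methide 12 (not isolated)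
Conditions: o-xylene, reflux (144 °C), 14 h
Reagents that add atoms: none
Why: The aromatic propargyl Claisen rearrangement can only reach the single free ortho carbon, and rearomatisation, 1,5-H shift and oxa-6π electrocyclisation then close the 2,2-dimethyl-2H-pyran with unambiguous regiochemistry.

**Step 7**
Reactants: 8 2-bromo-3-(methoxymethoxy)-5-methyl-6-[(3-methylbut-2-en-1-yl)oxy]benzaldehyde; 13 7-hydroxy-2,2-dimethyl-2H-chromene-8-carboxylic acid acetonide
Product: 17 2-[(7-hydroxy-2,2-dimethyl-2H-chromen-8-yl)carbonyl]-3-(methoxymethoxy)-5-methyl-6-[(3-methylbut-2-en-1-yl)oxy]benzaldehyde, via lithium morpholino alkoxide 14 (not isolated), via aryllithium 15 (not isolated), via tetrahedral adduct 16 (not isolated)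
Conditions: morpholine (1.1 equiv), n-BuLi (1.1 equiv), THF, −40 °C, then 8; n-BuLi (1.1 equiv), −78 °C, 20 min; 13 (1.2 equiv), THF, −78 → −30 °C; aq NH4Cl, −30 °C → rt
Reagents that add atoms: none
Why: With the aldehyde masked in situ as its α-amino alkoxide, fast Br/Li exchange at −78 °C spares the prenyl ether, the MOM-chelated aryllithium acylates the planar, tied-back benzodioxinone on its open π-face (nucleophilic acyl substitution), and the cold-stable tetrahedral adduct prevents a second addition and collapses on quench to ketone, free chromenol OH and CHO, erasing its transient stereocentres.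

**Step 8**
Reactants: 17 2-[(7-hydroxy-2,2-dimethyl-2H-chromen-8-yl)carbonyl]-3-(methoxymethoxy)-5-methyl-6-[(3-methylbut-2-en-1-yl)oxy]benzaldehyde
Product: 18 3-hydroxy-2-[(7-hydroxy-2,2-dimethyl-2H-chromen-8-yl)carbonyl]-5-methyl-6-[(3-methylbut-2-en-1-yl)oxy]benzaldehyde (CNP0150093.0)
Conditions: 2 M aq HCl (cat.), THF–i-PrOH, 35 °C, stopped at full conversion
Reagents that add atoms: none
Why: In this acid-catalysed acetal hydrolysis the MOM ether ortho to the diaryl ketone is the most labile group because its phenol is released into a strong intramolecular hydrogen bond, so it should leave in dilute aqueous acid before the aryl prenyl ether or the chromene can ionise, and no stereocentre is involved.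

**Compound list**
1 | 1-bromo-2,5-dimethoxy-4-methylbenzene | COc1cc(Br)c(OC)cc1C | starting material
2 | 2-bromo-3,6-dimethoxy-5-methylphenyllithium | COc1cc(C)c(OC)c([Li])c1Br | intermediate
3 | lithium (2-bromo-3,6-dimethoxy-5-methylphenyl)(dimethylamino)methoxide (racemic, transient) | COc1cc(C)c(OC)c(C(O[Li])N(C)C)c1Br | intermediate
4 | 2-bromo-3,6-dimethoxy-5-methylbenzaldehyde | COc1cc(C)c(OC)c(C=O)c1Br | intermediate
5 | 2-bromo-3,6-bis[(dibromoboryl)oxy]-5-methylbenzaldehyde | Cc1cc(OB(Br)Br)c(Br)c(C=O)c1OB(Br)Br | intermediate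
6 | 2-bromo-3,6-dihydroxy-5-methylbenzaldehyde | Cc1cc(O)c(Br)c(C=O)c1O | intermediate
7 | 2-bromo-6-hydroxy-3-(methoxymethoxy)-5-methylbenzaldehyde | COCOc1cc(C)c(O)c(C=O)c1Br | intermediate
8 | 2-bromo-3-(methoxymethoxy)-5-methyl-6-[(3-methylbut-2-en-1-yl)oxy]benzaldehyde | COCOc1cc(C)c(OCC=C(C)C)c(C=O)c1Br | intermediate
9 | 5-hydroxy-2,2-dimethyl-4H-1,3-benzodioxin-4-one (acetonide of 2,6-dihydroxybenzoic acid) | CC1(C)OC(=O)c2c(O)cccc2O1 | starting material
10 | 2,2-dimethyl-5-[(2-methylbut-3-yn-2-yl)oxy]-4H-1,3-benzodioxin-4-one | CC1(C)OC(=O)c2c(OC(C)(C)C#C)cccc2O1 | intermediate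
11 | 5-hydroxy-2,2-dimethyl-6-(3-methylbuta-1,2-dien-1-yl)-4H-1,3-benzodioxin-4-one | CC(C)=C=Cc1ccc2OC(C)(C)OC(=O)c2c1O | intermediate
12 | 2,2-dimethyl-6-(3-methylbut-2-en-1-ylidene)-4H-1,3-benzodioxine-4,5(6H)-dione (ortho-quinone methide) | CC(C)=CC=C1C=CC2=C(C1=O)C(=O)OC(C)(C)O2 | intermediate
13 | 7-hydroxy-2,2-dimethyl-2H-chromene-8-carboxylic acid acetonide (isopropylidene bridge between O7 and the C8 carboxyl) | CC1(C)C=Cc2ccc3OC(C)(C)OC(=O)c3c2O1 | intermediate
14 | lithium α-morpholino alkoxide of 8 (racemic, transient) | COCOc1cc(C)c(OCC=C(C)C)c(C(O[Li])N2CCOCC2)c1Br | intermediate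
15 | aryllithium from 14 (Li in place of Br) | COCOc1cc(C)c(OCC=C(C)C)c(C(O[Li])N2CCOCC2)c1[Li] | intermediate
16 | dilithium tetrahedral adduct of 15 on the lactone carbonyl of 13 (diastereomer mixture, transient) | COCOc1cc(C)c(OCC=C(C)C)c(C(O[Li])N2CCOCC2)c1C1(O[Li])OC(C)(C)Oc2ccc3C=CC(C)(C)Oc3c21 | intermediate
17 | 2-[(7-hydroxy-2,2-dimethyl-2H-chromen-8-yl)carbonyl]-3-(methoxymethoxy)-5-methyl-6-[(3-methylbut-2-en-1-yl)oxy]benzaldehyde | COCOc1cc(C)c(OCC=C(C)C)c(C=O)c1C(=O)c1c(O)ccc2C=CC(C)(C)Oc12 | intermediate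
18 | 3-hydroxy-2-[(7-hydroxy-2,2-dimethyl-2H-chromen-8-yl)carbonyl]-5-methyl-6-[(3-methylbut-2-en-1-yl)oxy]benzaldehyde (achiral) | CC(C)=CCOc1c(C)cc(O)c(C(=O)c2c(O)ccc3c2OC(C)(C)C=C3)c1C=O | target

**Total step count:** 8. **Longest linear sequence:** 6 (steps 1, 2, 3, 4, 7, 8). Steps 5 and 6 form the short ring-B branch.

**Three steps most likely to fail**

**Step 7.** The risks are steric: a doubly ortho-substituted aryllithium must build a tetra-ortho-substituted benzophenone. Masking of the hindered CHO may also be incomplete, and early collapse of the adduct would release acetone into the mixture.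

The fallback sets out from 8 and 13 and comes back at 18. It replaces the acyl transfer by addition to an aldehyde followed by oxidation. Compound 8 is treated with HC(OMe)3 and cat. PPTS in MeOH to give 2-bromo-3-(methoxymethoxy)-5-methyl-6-(prenyloxy)benzaldehyde dimethyl acetal F1. Compound 13 is reduced with DIBAL-H (CH2Cl2, −78 °C) through the aluminium hemiacetal F2 to 7-hydroxy-2,2-dimethyl-2H-chromene-8-carbaldehyde F3. MOMCl/K2CO3 converts this into 7-(methoxymethoxy)-2,2-dimethyl-2H-chromene-8-carbaldehyde F4. n-BuLi (THF, −78 °C) turns F1 into the acetal aryllithium F5, which adds to the much less hindered aldehyde F4 to give the racemic diaryl carbinol F6. Dess–Martin periodinane oxidises this to the fully protected benzophenone F7. One treatment with dilute aq HCl in THF removes the acetal and both MOM groups to give 18.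

**Step 8.** The risk is that acid cleaves or cyclises the aryl prenyl ether, hydrates the chromene, or traps the aldehyde as a cyclic acetal with the ring-B phenol.

The fallback sets out from 6 and comes back at 18. It changes the protecting-group strategy so that no acid is used late in the route. Compound 6 is alkylated on its free 3-OH with allyl bromide (1.05 equiv, K2CO3, acetone) to give 3-(allyloxy)-2-bromo-6-hydroxy-5-methylbenzaldehyde F8. Prenylation as in step 4 gives 3-(allyloxy)-2-bromo-5-methyl-6-(prenyloxy)benzaldehyde F9. This goes through the step 7 sequence with 13 by way of the allyl-series lithium morpholino alkoxide F10, the allyl-series aryllithium F11 and the allyl-series tetrahedral adduct F12, giving the O-allyl benzophenone F13. Cat. Pd(PPh3)4 with K2CO3 in MeOH at rt (Tsuji–Trost-type deallylation) removes the unsubstituted allyl ether. The trisubstituted prenyl ether does not ionise at this temperature, and the product is 18.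

**Step 1.** The risks are loss of LiBr to an aryne, halogen dance, or incomplete deprotonation.

The fallback sets out from 1 and comes back at 7. It replaces the carbanion chemistry by a phenol-directed electrophilic formylation. BBr3 converts 1 through the bromomethylhydroquinone bis(dibromoboryl) ether F14 into 2-bromo-5-methylbenzene-1,4-diol F15. One equivalent of MOMCl with K2CO3 protects the more acidic OH ortho to Br to give 5-bromo-4-(methoxymethoxy)-2-methylphenol F16. Casnati–Skattebøl ortho-formylation (MgCl2, Et3N, paraformaldehyde, MeCN, reflux) places the CHO on the only free position ortho to the remaining phenol, giving 7.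

**Further compounds**
F1 | step 7 | 2-bromo-3-(methoxymethoxy)-5-methyl-6-(prenyloxy)benzaldehyde dimethyl acetal | COCOc1cc(C)c(OCC=C(C)C)c(C(OC)OC)c1Br
F2 | step 7 | diisobutylaluminium hemiacetal from DIBAL-H addition to 13 | CC(C)C[Al](CC(C)C)OC1OC(C)(C)Oc2ccc3C=CC(C)(C)Oc3c21
F3 | step 7 | 7-hydroxy-2,2-dimethyl-2H-chromene-8-carbaldehyde | CC1(C)C=Cc2ccc(O)c(C=O)c2O1
F4 | step 7 | 7-(methoxymethoxy)-2,2-dimethyl-2H-chromene-8-carbaldehyde | COCOc1ccc2C=CC(C)(C)Oc2c1C=O
F5 | step 7 | aryllithium from F1 (Li in place of Br) | COCOc1cc(C)c(OCC=C(C)C)c(C(OC)OC)c1[Li]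
F6 | step 7 | racemic diaryl carbinol from F5 and F4 | COCOc1cc(C)c(OCC=C(C)C)c(C(OC)OC)c1C(O)c1c(OCOC)ccc2C=CC(C)(C)Oc12
F7 | step 7 | fully protected benzophenone (dimethyl acetal, two MOM ethers) | COCOc1cc(C)c(OCC=C(C)C)c(C(OC)OC)c1C(=O)c1c(OCOC)ccc2C=CC(C)(C)Oc12
F8 | step 8 | 3-(allyloxy)-2-bromo-6-hydroxy-5-methylbenzaldehyde | C=CCOc1cc(C)c(O)c(C=O)c1Br
F9 | step 8 | 3-(allyloxy)-2-bromo-5-methyl-6-(prenyloxy)benzaldehyde | C=CCOc1cc(C)c(OCC=C(C)C)c(C=O)c1Br
F10 | step 8 | lithium α-morpholino alkoxide of F9 | C=CCOc1cc(C)c(OCC=C(C)C)c(C(O[Li])N2CCOCC2)c1Br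
F11 | step 8 | aryllithium from F10 | C=CCOc1cc(C)c(OCC=C(C)C)c(C(O[Li])N2CCOCC2)c1[Li]
F12 | step 8 | dilithium tetrahedral adduct of F11 on 13 | C=CCOc1cc(C)c(OCC=C(C)C)c(C(O[Li])N2CCOCC2)c1C1(O[Li])OC(C)(C)Oc2ccc3C=CC(C)(C)Oc3c21
F13 | step 8 | 3-(allyloxy)-2-[(7-hydroxy-2,2-dimethyl-2H-chromen-8-yl)carbonyl]-5-methyl-6-(prenyloxy)benzaldehyde | C=CCOc1cc(C)c(OCC=C(C)C)c(C=O)c1C(=O)c1c(O)ccc2C=CC(C)(C)Oc12
F14 | step 1 | 1-bromo-2,5-bis[(dibromoboryl)oxy]-4-methylbenzene | Cc1cc(OB(Br)Br)c(Br)cc1OB(Br)Br
F15 | step 1 | 2-bromo-5-methylbenzene-1,4-diol | Cc1cc(O)c(Br)cc1O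
F16 | step 1 | 5-bromo-4-(methoxymethoxy)-2-methylphenol | COCOc1cc(C)c(O)cc1Br
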